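All runs were computed from invented constants; noise was put on by code.

Per hour, as a fraction of the Xa charged, the zeta run made 0.184 h⁻¹ of Ul on average up to its last reading and the delta run 0.223 h⁻¹, so I replaced each curve by its mean and divided the logarithm of that ratio by the logarithm of the ratio of Qo charges, which gave an apparent reaction order that I call the mean-rate order in Qo, 0.432, a reading that carries the scatter of both runs.

| setting | zeta | delta | alpha | flask |
|---|---|---|---|---|
| Xa | 20 mM | 20 mM | 40 mM | 20 mM |
| Qo | 70 mM | 110 mM | 50 mM | 50.0 mM |
| remark | run made earlier | run made earlier | run made earlier |  |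
| time |  |  |  | 1.0 h |
| volume of the second phase over the first |  |  |  | 2.0 |

| run | time / min | Ul / % |
|---|---|---|
| zeta | 4.00 | 0.8 |
| zeta | 12.0 | 2.3 |
| zeta | 20.0 | 5.5 |
| zeta | 30.0 | 9.8 |
| zeta | 50.0 | 15.3 |
| delta | 4.00 | 0.8 |
| delta | 12.0 | 4.2 |
| delta | 20.0 | 7.9 |
| delta | 30.0 | 14.4 |
| delta | 50.0 | 18.6 |
| alpha | 10.0 | 1.6 |
| alpha | 20.0 | 3.9 |
| alpha | 30.0 | 6.3 |
| alpha | 40.0 | 8.6 |
| alpha | 50.0 | 9.5 |

(readings scatter by 0.5 percentage points)

- in the second phase: Qo; everything else is in the first
- charges count per volume of the first phase; a concentration in a rate is the amount of a species over the volume of its own phase; every rate counts per litre of the first phase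
- the earlier runs hold the two phases in the same ratio of volumes as the flask asked about

- maple: doubling the amount of Qo, all else as stated
- oak: doubling the transfer coefficient of Qo, all else as stated

* the Ul standing at 1.0 h, as a percentage of the Xa charged
* the change that raises the amount of Ul at 1.0 h, in percent of the Xa charged most ("none" if none brings more than 2 percentage points) (maple / oak / none)
* amount of Ul at 1.0 h, in percent of the Xa charged, after oak

Scaled to the flask's Qo charge, the zeta mean held for 1.0 h gave an upper estimate of 15.9%, but the last stretch of the delta run read 0.126 h⁻¹, below its mean, so I took the mean to err upward and set a lower estimate of 13.2%, by letting the scaled curve stand still after the time of the last zeta reading. I committed to the middle, 14.6%, and to a gain of 5.1 percentage points from maple, above the 2 points bar; the order says nothing of oak, which changes no charge.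

The forecast, “Maple is best”, put Ul at 14%, chose maple and gave 16.5% after oak.

The flask stood at 13.5% of Ul, between my two estimates; maple gained 5.5 points and oak 2 points, the oak flask reaching 15.5%.

    Qe ⇌ Qo, rate k1*([Qe] - [Qo]/K1) per volume of the first phase (partition coefficient = 2.11, kL = 5.75 × 10⁻⁴ s⁻¹)
    Xa + Qe ⇌ Ul (K = 57.4 L mol⁻¹, k = 0.0157 L mol⁻¹ s⁻¹)
    Qe + Ul → Kj (k = 0.0303 L mol⁻¹ s⁻¹)

The flask's own mean rate over 1.0 h was 0.135 h⁻¹, under the scaled mean, and its Ul multiplied by two to the power 0.432 gave 18.2% for the maple flask, which stood at 19.1%. At 1.00 h in the flask, Ul was made 1.75 times as fast as it was used up, each step taken net.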